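## Structural features

The target is the isovanillate (3-hydroxy-4-methoxybenzoate) ester of a sesquiterpenoid core in which a cyclopentane and a cycloheptane share the C3a–C8a bond (azulene numbering) and are trans-fused. The five-membered ring carries a trisubstituted epoxide across C1–C2 with a methyl group on C2. The seven-membered ring carries the isopropyl group on C4, the ester oxygen on C5 and a tertiary methyl carbinol on C7. There are seven stereocentres: C2–C1–C8a–C3a–C4–C5 form an unbroken chain of six, while C7 is insulated by the methylenes C6 and C8 but stands cis-1,3 to the C5 oxygen. The epoxide oxygen, the C7 hydroxyl, the C5 oxygen and the isopropyl group all lie on one face (α), and the fusion hydrogens are trans (C8a–H β, C3a–H α). The fragile groups are the epoxide (acid, hydride, nucleophiles), the aryl ester (hydride, strong base), the tertiary alcohol (dehydration) and the electron-rich phenol (oxidants). The real difficulty is the trans-fused seven-membered ring flanked by four contiguous carbon stereocentres, together with the late distinction of two alkenes and of their faces. The key step exploits the fact that C7 is a methyl carbinol between two CH2 groups. It is the hydration product of an exocyclic methylene, so C7 can enter as the sp2 carbon of a 2-bromoallyl unit and be joined to a primary halide at C8, closing the cycloheptane at a bond that touches no stereocentre.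

## Logic of the disconnections

34 ⇒ 33 ⇒ 32. No skeletal bond is cut: the phenol is unmasked last and the C1–C2 epoxide is taken back to the cyclopentene. The epoxide cannot survive hydride or nucleophilic steps, and a free phenol is incompatible with peroxide oxidants and with acylation. The gain is that all earlier chemistry handles two plain alkenes. The demand is an epoxidation on the α face of C1=C2, asked of the C7 hydroxyl as directing group, and a desilylation that spares ester and epoxide.

32 ⇒ 27 + 30. The C5–O acyl bond is cut, because the aromatic acid is a commercial unit (made ready from 28) and the ester is the only link between the two halves. The gain is convergence, and no arene is carried through the ring-forming chemistry. The forward step must acylate the hindered secondary C5 hydroxyl, cis to the isopropyl group, and leave the tertiary C7 hydroxyl alone.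

27 ⇒ 26 ⇒ 25. The C7 carbinol is taken back through the spiro-oxirane to the exocyclic methylene. C7 lies between two methylenes and its oxygen is cis-1,3 to the C5 hydroxyl, so the C5 hydroxyl can steer the oxidation. The gain is that C7 loses its stereocentre and becomes the sp2 carbon that the ring closure needs. The demand is oxygen delivery syn to C5–OH, hydride opening at the CH2 terminus, and no reaction at C1=C2.

25 ⇒ 24 ⇒ 23. After the silyl ether is put back, the C7–C8 bond is cut (the key disconnection). This opens the seven-membered ring to a trans-1,2-disubstituted cyclopentene bearing a vinyl bromide and a primary iodide. Neither C7 nor C8 is stereogenic and the cut lies away from C3a, C4 and C5. The gain is one ring less and a monocyclic problem. The demand is to join two electrophilic carbons within one molecule, cross-selectively, without disturbing the silyl ether, the two alkenes or any stereocentre.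

23 ⇒ 22 ⇒ 21 ⇒ 20 ⇒ 17 + 18. The C5–C6 bond is cut, since a homoallylic alcohol carrying a 2-bromoallyl group is the retron of a Barbier allylation of an aldehyde. The gain is that C6, C7 and the exocyclic carbon come from one three-carbon piece. The addition itself cannot be trusted to set C5 (Felkin–Anh attack anti to the ring substituent would favour the wrong epimer). The configuration is therefore set afterwards by oxidation and reagent-controlled reduction, in which the Felkin–Anh preference works in the right direction, and the alkyl iodide must survive all of it.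

17 ⇒ 16 ⇒ 15 ⇒ 14 ⇒ 13 ⇒ 9 + 10. After functional-group interchange (aldehyde to ester, iodide to alcohol to silane), the C2–CH3 and C8a–C8 bonds are cut. A 3-methylcyclopentene with a trans carbon substituent at the allylic position maps onto conjugate addition to an enone, regiospecific O-trapping of the enolate and cross-coupling. The gain is that two substituents and the alkene position come from one enone, with C8a set trans to the C3a side chain. The demand is attack anti to that bulky side chain, enolate trapping without equilibration, and a methyl coupling that tolerates the ester and the alkoxysilane.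

9 ⇒ 8 ⇒ 7 ⇒ 4 ⇒ 2 + 3 ⇒ 1. The C2 carbonyl is removed (allylic oxidation transform), the C3a–C4 bond is cut through the [3,3] retron of a γ,δ-unsaturated acid, and then the ester C–O bond is cut. C3a and C4 are adjacent tertiary centres best made together by a sigmatropic shift that passes chirality on from one carbinol centre. The gain is two stereocentres from one, from a five-carbon enone and a five-carbon acid chloride. The demand is an enantioselective reduction of 1, control of ketene acetal geometry and of the boat transition state, and oxidation at C2 only.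

## Other disconnections considered

Alternative 1: Catalytic Diels–Alder.
- Cut: C3a–C4 and C8–C8a of a cyclohexene holding C4, C5, C7, C8, C8a and C3a, with C6 inserted later between C5 and C7.
- Forward key step: endo-selective [4+2] cycloaddition of silyloxydiene A1 with dienal A2 under a chiral oxazaborolidinium triflimide Lewis acid, to give A3.
- In favour: one catalytic, enantioselective event would fix C8a, C3a and C4 together. The para rule for a 2-silyloxydiene and the endo rule both point to the required isomer. The chosen plan needs three separate stereo-defining operations for the same centres, so on stereochemical economy A3 is the better intermediate.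
- Against: A2 is a β-substituted enal of modest reactivity whose skipped diene can slip into conjugation under the Lewis acid. A1 is hindered and its (Z)-geometry must be secured. After the cycloaddition there remain a regioselective one-carbon insertion on the more substituted side of C5, creation of the C7 carbinol at a carbon that already bears its methyl group, reduction at C5, and closure of the cyclopentene from the aldehyde and the methallyl arm.
- Structure: both plans reach the same trans-fused array. A3 has the three ring carbons in place but neither the seven- nor the five-membered ring.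
- Mechanism: a concerted, catalyst-controlled cycloaddition against stepwise, largely substrate-controlled chemistry. Ring expansion avoids a medium-ring cyclisation, so on ring-formation risk it is equal or better, but it adds a regiochemical question at C6.
- Step economy: probably about equal, since the steps saved early are spent on expansion and on the C5/C7 oxidation pattern. The chosen plan gets the C7 methylene directly from the ring closure.

Alternative 2: Isovanillate ring grown on the ester.
- Cut: the arene bonds C2'–C3' and C4'–C5', so that the benzoate is assembled on the C5 oxygen.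
- Forward key step: a 2-pyrone-5-carbonyl unit is attached to C5–OH of 27 to give A4. Inverse-demand cycloaddition with ketene acetal A5, extrusion of CO2 and loss of methanol would then give A6, which is the same compound as 32.
- In favour: the small, electron-poor acyl unit should acylate the hindered C5 hydroxyl more easily than an electron-rich aroyl donor, and on this point it is the better plan. The 3-silyloxy-4-methoxy pattern arises regiospecifically. The silyl group comes in with A5, which is equal to the separate protection of 28.
- Against: it solves nothing in the bicyclic core, since 27 is still required. A5 is moisture-sensitive, must be prepared, and could add to the free tertiary hydroxyl. A4 is sensitive to nucleophiles.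
- Structure: identical product.
- Mechanism: a pericyclic cascade in place of a simple acyl transfer.
- Step economy: two main-line steps plus the preparation of A5, against one main-line step plus one side step, so no gain. It is a local variant of step 20, not a rival to the key step.

Alternative 3: Ireland–Claisen ring contraction.
- Cut: C3a–C8a.
- Forward key step: the silyl ketene acetal of the eleven-membered (E)-allylic lactone A7 undergoes a transannular [3,3] shift to A8, with the carboxyl carbon as C3 and a vinyl group as C1=C2.
- In favour: the fusion bond and both fusion centres form in one stereospecific step. Contraction of a large lactone to a seven-membered carbocycle is a well-documented way to make such rings, so on precedent for the ring-forming event it is better than the nickel closure. The C5 and C7 oxygens are in place before the ring forms, so no late hydration is needed.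
- Against: A7 requires an open chain already holding C4, C5 and the tertiary C7 centre plus an (E)-allylic alcohol, followed by a strained eleven-membered lactonisation. The boat-or-chair choice in the transannular shift decides C3a/C8a relative to C4 and is hard to foresee. A8 still lacks C2 with its methyl group, so the cyclopentene must be annulated from the carboxyl and vinyl groups, including removal of the C3 oxygen.
- Structure: A8 has the oxygenated seven-membered ring but no five-membered ring, whereas the chosen plan has the five-membered ring first.
- Mechanism: a pericyclic step that creates two centres, against an organometallic closure that creates none and is therefore stereochemically simpler.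
- Step economy: probably longer than the chosen plan.

Key step: step 15

Remark on the chemistry: the locants C1–C8a are the azulene locants of the target and are used for the same carbons in every intermediate; α is the face of the C5 oxygen; isovanillic acid is taken as a commercial material.

## Steps

Step 1
Reactants: 1 cyclopent-2-en-1-one
Product: 2 (1S)-cyclopent-2-en-1-ol
Conditions: (R)-2-methyl-CBS-oxazaborolidine (10 mol %), catecholborane, toluene, −78 °C
Reagents that add atoms: none
Why: Corey–Bakshi–Shibata reduction; the alkene arm acts as the large group, so the (R)-catalyst should deliver hydride to give the (S)-allylic alcohol, and catecholborane at low temperature avoids conjugate reduction.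

Step 2
Reactants: 2 (1S)-cyclopent-2-en-1-ol; 3 3-methylbutanoyl chloride (isovaleryl chloride)
Product: 4 (1S)-cyclopent-2-en-1-yl 3-methylbutanoate
Conditions: Et3N, DMAP (cat.), CH2Cl2, 0 °C
Reagents that add atoms: none
Why: Acyl transfer to the allylic alcohol under nucleophilic catalysis; the carbinol stereocentre is not touched.

Step 3
Reactants: 4 (1S)-cyclopent-2-en-1-yl 3-methylbutanoate
Product: 7 (2S)-2-[(1R)-cyclopent-2-en-1-yl]-3-methylbutanoic acid, via Z-silyl ketene acetal 5 (not isolated), via trimethylsilyl ester 6 (not isolated)
Conditions: LiN(i-Pr)2, THF–DMPU (3:1), −78 °C; Me3SiCl; −78 → 50 °C; then 1 M HCl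
Reagents that add atoms: none
Why: Ireland–Claisen rearrangement; enolisation in the presence of DMPU should give the ketene acetal with isopropyl cis to OSiMe3, which can pass through a boat transition state with both the silyloxy and the isopropyl group turned away from the ring methylenes. Suprafacial transfer from the (S)-carbinol sets C3a (R), and the boat with this acetal geometry sets C4 (S).

Step 4
Reactants: 7 (2S)-2-[(1R)-cyclopent-2-en-1-yl]-3-methylbutanoic acid
Product: 8 methyl (2S)-2-[(1R)-cyclopent-2-en-1-yl]-3-methylbutanoate
Conditions: MeI, K2CO3, DMF, rt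
Reagents that add atoms: iodomethane, CI
Why: Carboxylate O-alkylation (SN2) under mild base; the hindered α-centre C4 should not epimerise.

Step 5
Reactants: 8 methyl (2S)-2-[(1R)-cyclopent-2-en-1-yl]-3-methylbutanoate
Product: 9 methyl (2S)-3-methyl-2-[(1R)-4-oxocyclopent-2-en-1-yl]butanoate
Conditions: Rh2(cap)4 (dirhodium tetracaprolactamate, 1 mol %), t-BuOOH (70 % aq.), K2CO3, CH2Cl2, rt
Reagents that add atoms: tert-butyl hydroperoxide, CC(C)(C)OO
Why: Radical allylic oxidation; hydrogen abstraction at the unhindered ring CH2 (C2) and oxygenation at that same, less hindered terminus of the allyl radical should give the 4-substituted cyclopentenone, the tertiary C3a–H being shielded by the branched side chain.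

Step 6
Reactants: 9 methyl (2S)-3-methyl-2-[(1R)-4-oxocyclopent-2-en-1-yl]butanoate; 10 (chloromethyl)dimethyl(propan-2-yloxy)silane
Product: 13 methyl (2S)-2-[(1S,2S)-2-{[dimethyl(propan-2-yloxy)silyl]methyl}-4-{[(trifluoromethyl)sulfonyl]oxy}cyclopent-3-en-1-yl]-3-methylbutanoate, via Grignard reagent 11 (not isolated), via chloromagnesium enolate 12 (not isolated)
Conditions: 10, Mg, THF, rt; then CuBr·SMe2 (15 mol %), 9, THF, −78 °C; then N-(5-chloropyridin-2-yl)bis(trifluoromethanesulfonimide), −78 → 0 °C
Reagents that add atoms: N-(5-chloropyridin-2-yl)-1,1,1-trifluoro-N-[(trifluoromethyl)sulfonyl]methanesulfonamide, O=S(=O)(N(c1ccc(Cl)cn1)S(=O)(=O)C(F)(F)F)C(F)(F)F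
Why: Copper-catalysed conjugate addition of the silylmethyl Grignard reagent (a hydroxymethyl anion equivalent) should occur anti to the bulky C3a side chain and set C8a trans. The regiodefined enolate is trapped on oxygen as the enol triflate, which fixes the later alkene at C1=C2.

Step 7
Reactants: 13 enol triflate (name as in step 6)
Product: 14 methyl (2S)-2-[(1S,2S)-2-{[dimethyl(propan-2-yloxy)silyl]methyl}-4-methylcyclopent-3-en-1-yl]-3-methylbutanoate
Conditions: MeZnCl, Pd(PPh3)4 (5 mol %), THF, 50 °C
Reagents that add atoms: methylzinc chloride, C[Zn]Cl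
Why: Negishi coupling of the alkenyl triflate installs the C2 methyl group without moving the alkene; ester and alkoxysilane are inert to the organozinc.

Step 8
Reactants: 14 (name as in step 7)
Product: 15 methyl (2S)-2-[(1R,2S)-2-(hydroxymethyl)-4-methylcyclopent-3-en-1-yl]-3-methylbutanoate
Conditions: 30 % H2O2, KF, KHCO3, THF–MeOH (1:1), rt
Reagents that add atoms: hydrogen peroxide, OO
Why: Tamao oxidation; peroxide attack at fluoride-activated silicon and 1,2-shift of C8 from silicon to oxygen turn C–Si into C–OH without change at C8a, and basic hydrogen peroxide does not epoxidise the alkene.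

Step 9
Reactants: 15 (name as in step 8)
Product: 16 methyl (2S)-2-[(1S,2S)-2-(iodomethyl)-4-methylcyclopent-3-en-1-yl]-3-methylbutanoate
Conditions: I2, PPh3, imidazole, CH2Cl2, 0 °C → rt
Reagents that add atoms: iodine, II
Why: Appel-type iodination of the primary alcohol by SN2 displacement of the oxyphosphonium group; prompt conversion also forestalls lactonisation onto the ester.

Step 10
Reactants: 16 (name as in step 9)
Product: 17 (2S)-2-[(1S,2S)-2-(iodomethyl)-4-methylcyclopent-3-en-1-yl]-3-methylbutanal
Conditions: i-Bu2AlH (1.2 equiv), CH2Cl2, −78 °C; then aq. potassium sodium tartrate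
Reagents that add atoms: none
Why: Partial reduction of the hindered methyl ester; the aluminium hemiacetal should persist at −78 °C and release the aldehyde on work-up, while the primary iodide is inert to i-Bu2AlH at this temperature.

Step 11
Reactants: 17 (name as in step 10); 18 2,3-dibromoprop-1-ene
Product: 20 (4RS,5S)-2-bromo-5-[(1S,2S)-2-(iodomethyl)-4-methylcyclopent-3-en-1-yl]-6-methylhept-1-en-4-ol, via 2-bromoallylindium dibromide 19 (not isolated)
Conditions: In powder, THF–H2O (1:1), rt
Reagents that add atoms: none
Why: Barbier allylation; indium inserts only into the allylic C–Br bond and the allylindium adds to the aldehyde in water without touching the vinyl bromide or the alkyl iodide. C5 forms as a mixture that the next two steps converge.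

Step 12
Reactants: 20 (name as in step 11)
Product: 21 (5S)-2-bromo-5-[(1S,2S)-2-(iodomethyl)-4-methylcyclopent-3-en-1-yl]-6-methylhept-1-en-4-one
Conditions: Dess–Martin periodinane, NaHCO3, CH2Cl2, 0 °C
Reagents that add atoms: none
Why: Dess–Martin oxidation under buffered, non-basic conditions should converge both C5 epimers to one ketone without moving the β,γ-alkene into conjugation or epimerising C4.

Step 13
Reactants: 21 (name as in step 12)
Product: 22 (4R,5S)-2-bromo-5-[(1S,2S)-2-(iodomethyl)-4-methylcyclopent-3-en-1-yl]-6-methylhept-1-en-4-ol
Conditions: (S)-2-methyl-CBS-oxazaborolidine (20 mol %), catecholborane, toluene, −78 → −40 °C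
Reagents that add atoms: none
Why: Corey–Bakshi–Shibata reduction; the branched C4 side is the large group and the CH2 of the bromoallyl arm the small one, so the (S)-catalyst should give (R)-C5. Felkin–Anh attack anti to the cyclopentenyl group points the same way (matched case).

Step 14
Reactants: 22 (name as in step 13)
Product: 23 tert-butyl{[(4R,5S)-2-bromo-5-[(1S,2S)-2-(iodomethyl)-4-methylcyclopent-3-en-1-yl]-6-methylhept-1-en-4-yl]oxy}dimethylsilane
Conditions: t-BuMe2SiOTf, 2,6-lutidine, CH2Cl2, −78 → 0 °C
Reagents that add atoms: tert-butyldimethylsilyl trifluoromethanesulfonate, CC(C)(C)[Si](C)(C)OS(=O)(=O)C(F)(F)F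
Why: Silylation of the hindered secondary alcohol with the silyl triflate; the ether blocks O-alkylation by C8–I and is stable to the reductive coupling.

Step 15
Reactants: 23 (name as in step 14)
Product: 24 tert-butyl{[(3aR,4S,5R,8aS)-2-methyl-7-methylidene-4-(propan-2-yl)-3,3a,4,5,6,7,8,8a-octahydroazulen-5-yl]oxy}dimethylsilane
Conditions: NiBr2(dme) (30 mol %), 4,4'-di-tert-butyl-2,2'-bipyridine (33 mol %), Mn powder (4 equiv), NaI (0.5 equiv), DMA, 40 °C, 23 added by syringe pump (final 0.005 M)
Reagents that add atoms: none
Why: Nickel-catalysed reductive cross-electrophile coupling of an alkyl iodide with a vinyl bromide, run intramolecularly; the closest known reaction type is the intermolecular coupling under the same NiBr2(dme)/bipyridine/Mn system. Zerovalent nickel on the bipyridine ligand should insert into the C7–Br bond by two-electron oxidative addition, which is faster for the sp2 bromide than for the sp3 iodide. The C8–I bond is cleaved by halogen-atom abstraction at low-valent nickel, the primary C8 radical is captured by the vinylnickel centre of the same molecule to give a trivalent eight-membered nickelacycle, and reductive elimination forms C7–C8 while Mn returns nickel to the zerovalent state. The seven-membered ring thus closes in the reductive elimination (contraction of the nickelacycle; 7-exo with respect to the methylene, which stays exocyclic), and the trans arms on the cyclopentene hold C7 and C8 within reach for an unstrained trans-fused hydroazulene. No stereocentre is formed, and C3a, C4, C5 and C8a are untouched because no carbanion or base is present. The selectivity needed is cross- over homo-coupling, secured by the different activation modes of the two halides; cyclisation over oligomerisation, secured by slow addition into a sizeable nickel reservoir at high dilution; and radical capture over 3-exo attack on C1=C2 (reversible and unproductive) or 1,5-hydrogen transfer from C5–H (hindered by the bulky silyl ether, which also blocks O-alkylation by C8).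

Step 16
Reactants: 24 (name as in step 15)
Product: 25 (3aR,4S,5R,8aS)-2-methyl-7-methylidene-4-(propan-2-yl)-3,3a,4,5,6,7,8,8a-octahydroazulen-5-ol
Conditions: Bu4NF, THF, rt → 40 °C
Reagents that add atoms: none
Why: Fluoride cleavage of the silyl ether frees the C5 hydroxyl needed as directing group; nothing else in the molecule is fluoride-sensitive.

Step 17
Reactants: 25 (name as in step 16)
Product: 26 (3aR,4S,5R,7R,8aS)-2-methyl-4-(propan-2-yl)-3,3a,4,5,6,7,8,8a-octahydrospiro[azulene-7,2'-oxiran]-5-ol (oxirane oxygen on the α face of C7, cis to C5–OH)
Conditions: VO(acac)2 (5 mol %), t-BuOOH (decane), CH2Cl2, 0 °C → rt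
Reagents that add atoms: tert-butyl hydroperoxide, CC(C)(C)OO
Why: Vanadium-catalysed hydroxyl-directed epoxidation of the homoallylic exocyclic alkene; the C5 vanadate should deliver oxygen to the α face of C7, and the remote, undirected C1=C2 alkene reacts much more slowly with this reagent.

Step 18
Reactants: 26 (name as in step 17)
Product: 27 (3aR,4S,5R,7R,8aS)-2,7-dimethyl-4-(propan-2-yl)-3,3a,4,5,6,7,8,8a-octahydroazulene-5,7-diol
Conditions: LiAlH4, THF, 0 °C → rt
Reagents that add atoms: none
Why: Hydride opens the spiro-epoxide at its unsubstituted CH2 carbon (SN2) and the oxygen stays on C7, so CH3 ends β and OH α: the cis-1,3-diol with C7 (R).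

Step 19
Reactants: 28 3-hydroxy-4-methoxybenzoic acid (isovanillic acid)
Product: 30 3-[(tert-butyldimethylsilyl)oxy]-4-methoxybenzoic acid, via bis-silyl derivative 29 (not isolated)
Conditions: t-BuMe2SiCl (2.3 equiv), imidazole, DMF, rt; then AcOH–THF–H2O, rt
Reagents that add atoms: tert-butyldimethylsilyl chloride, CC(C)(C)[Si](C)(C)Cl
Why: Exhaustive silylation followed by mild acid hydrolysis, which cleaves the labile silyl ester but not the aryl silyl ether.

Step 20
Reactants: 27 (name as in step 18); 30 3-[(tert-butyldimethylsilyl)oxy]-4-methoxybenzoic acid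
Product: 32 (3aR,4S,5R,7R,8aS)-7-hydroxy-2,7-dimethyl-4-(propan-2-yl)-3,3a,4,5,6,7,8,8a-octahydroazulen-5-yl 3-[(tert-butyldimethylsilyl)oxy]-4-methoxybenzoate, via mixed anhydride 31 (not isolated)
Conditions: 30, 2,4,6-trichlorobenzoyl chloride, Et3N, THF, rt; then 27, DMAP, toluene, 40 °C
Reagents that add atoms: none
Why: Yamaguchi esterification; DMAP attacks the less hindered aroyl carbonyl of the mixed anhydride and passes the acyl group to the secondary C5 hydroxyl, while the tertiary C7 hydroxyl does not compete.

Step 21
Reactants: 32 (name as in step 20)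
Product: 33 (1S,2R,3aR,4S,5R,7R,8aS)-1,2-epoxy-7-hydroxy-2,7-dimethyl-4-(propan-2-yl)decahydroazulen-5-yl 3-[(tert-butyldimethylsilyl)oxy]-4-methoxybenzoate
Conditions: VO(acac)2 (10 mol %), t-BuOOH (decane), CH2Cl2, 0 °C → rt
Reagents that add atoms: tert-butyl hydroperoxide, CC(C)(C)OO
Why: Hydroxyl-directed epoxidation; the C7 alkoxide on vanadium is bishomoallylic to C1=C2 and cis-1,3 to the C8a–C1 bond, so it should deliver oxygen to the α face and set C1 (S) and C2 (R). The resulting syn epoxy alcohol cannot cyclise, because backside attack on the oxirane from the same face is impossible.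

Step 22
Reactants: 33 (name as in step 21)
Product: 34 (1S,2R,3aR,4S,5R,7R,8aS)-1,2-epoxy-7-hydroxy-2,7-dimethyl-4-(propan-2-yl)decahydroazulen-5-yl 3-hydroxy-4-methoxybenzoate (CNP0106636.1)
Conditions: Bu4NF, AcOH (1:1), THF, 0 °C
Reagents that add atoms: none
Why: Buffered fluoride removes the aryl silyl ether, which is far more labile than an alkyl one, without opening the epoxide or cleaving the ester.

## Compound list

1 | cyclopent-2-en-1-one | O=C1C=CCC1 | starting material
2 | (1S)-cyclopent-2-en-1-ol | O[C@@H]1C=CCC1 | intermediate
3 | 3-methylbutanoyl chloride | CC(C)CC(Cl)=O | starting material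
4 | (1S)-cyclopent-2-en-1-yl 3-methylbutanoate | CC(C)CC(=O)O[C@@H]1C=CCC1 | intermediate
5 | {[(1Z)-1-{[(1S)-cyclopent-2-en-1-yl]oxy}-3-methylbut-1-en-1-yl]oxy}trimethylsilane (not isolated) | CC(C)/C=C(\O[Si](C)(C)C)O[C@@H]1C=CCC1 | intermediate
6 | trimethylsilyl (2S)-2-[(1R)-cyclopent-2-en-1-yl]-3-methylbutanoate (not isolated) | C[Si](C)(C)OC(=O)[C@@H](C(C)C)[C@H]1C=CCC1 | intermediate
7 | (2S)-2-[(1R)-cyclopent-2-en-1-yl]-3-methylbutanoic acid | OC(=O)[C@@H](C(C)C)[C@H]1C=CCC1 | intermediate
8 | methyl (2S)-2-[(1R)-cyclopent-2-en-1-yl]-3-methylbutanoate | COC(=O)[C@@H](C(C)C)[C@H]1C=CCC1 | intermediate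
9 | methyl (2S)-3-methyl-2-[(1R)-4-oxocyclopent-2-en-1-yl]butanoate | COC(=O)[C@@H](C(C)C)[C@H]1C=CC(=O)C1 | intermediate
10 | (chloromethyl)dimethyl(propan-2-yloxy)silane | CC(C)O[Si](C)(C)CCl | starting material
11 | {[dimethyl(propan-2-yloxy)silyl]methyl}magnesium chloride (not isolated) | CC(C)O[Si](C)(C)C[Mg]Cl | intermediate
12 | chloromagnesium enolate corresponding to 13, OMgCl in place of the triflate (not isolated) | COC(=O)[C@@H](C(C)C)[C@@H]1CC(O[Mg]Cl)=C[C@H]1C[Si](C)(C)OC(C)C | intermediate
13 | methyl (2S)-2-[(1S,2S)-2-{[dimethyl(propan-2-yloxy)silyl]methyl}-4-{[(trifluoromethyl)sulfonyl]oxy}cyclopent-3-en-1-yl]-3-methylbutanoate | COC(=O)[C@@H](C(C)C)[C@@H]1CC(OS(=O)(=O)C(F)(F)F)=C[C@H]1C[Si](C)(C)OC(C)C | intermediate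
14 | methyl (2S)-2-[(1S,2S)-2-{[dimethyl(propan-2-yloxy)silyl]methyl}-4-methylcyclopent-3-en-1-yl]-3-methylbutanoate | COC(=O)[C@@H](C(C)C)[C@@H]1CC(C)=C[C@H]1C[Si](C)(C)OC(C)C | intermediate
15 | methyl (2S)-2-[(1R,2S)-2-(hydroxymethyl)-4-methylcyclopent-3-en-1-yl]-3-methylbutanoate | COC(=O)[C@@H](C(C)C)[C@@H]1CC(C)=C[C@H]1CO | intermediate
16 | methyl (2S)-2-[(1S,2S)-2-(iodomethyl)-4-methylcyclopent-3-en-1-yl]-3-methylbutanoate | COC(=O)[C@@H](C(C)C)[C@@H]1CC(C)=C[C@H]1CI | intermediate
17 | (2S)-2-[(1S,2S)-2-(iodomethyl)-4-methylcyclopent-3-en-1-yl]-3-methylbutanal | O=C[C@@H](C(C)C)[C@@H]1CC(C)=C[C@H]1CI | intermediate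
18 | 2,3-dibromoprop-1-ene | C=C(Br)CBr | starting material
19 | (2-bromoprop-2-en-1-yl)indium dibromide, one representation of the allylindium species (not isolated) | C=C(Br)C[In](Br)Br | intermediate
20 | (4RS,5S)-2-bromo-5-[(1S,2S)-2-(iodomethyl)-4-methylcyclopent-3-en-1-yl]-6-methylhept-1-en-4-ol | OC(CC(Br)=C)[C@@H](C(C)C)[C@@H]1CC(C)=C[C@H]1CI | intermediate
21 | (5S)-2-bromo-5-[(1S,2S)-2-(iodomethyl)-4-methylcyclopent-3-en-1-yl]-6-methylhept-1-en-4-one | O=C(CC(Br)=C)[C@@H](C(C)C)[C@@H]1CC(C)=C[C@H]1CI | intermediate
22 | (4R,5S)-2-bromo-5-[(1S,2S)-2-(iodomethyl)-4-methylcyclopent-3-en-1-yl]-6-methylhept-1-en-4-ol | O[C@H](CC(Br)=C)[C@@H](C(C)C)[C@@H]1CC(C)=C[C@H]1CI | intermediate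
23 | tert-butyl{[(4R,5S)-2-bromo-5-[(1S,2S)-2-(iodomethyl)-4-methylcyclopent-3-en-1-yl]-6-methylhept-1-en-4-yl]oxy}dimethylsilane | CC(C)(C)[Si](C)(C)O[C@H](CC(Br)=C)[C@@H](C(C)C)[C@@H]1CC(C)=C[C@H]1CI | intermediate
24 | tert-butyl{[(3aR,4S,5R,8aS)-2-methyl-7-methylidene-4-(propan-2-yl)-3,3a,4,5,6,7,8,8a-octahydroazulen-5-yl]oxy}dimethylsilane | CC(C)(C)[Si](C)(C)O[C@@H]2CC(=C)C[C@H]3[C@@H](CC(C)=C3)[C@@H]2C(C)C | intermediate
25 | (3aR,4S,5R,8aS)-2-methyl-7-methylidene-4-(propan-2-yl)-3,3a,4,5,6,7,8,8a-octahydroazulen-5-ol | O[C@@H]2CC(=C)C[C@H]3[C@@H](CC(C)=C3)[C@@H]2C(C)C | intermediate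
26 | (3aR,4S,5R,7R,8aS)-2-methyl-4-(propan-2-yl)-3,3a,4,5,6,7,8,8a-octahydrospiro[azulene-7,2'-oxiran]-5-ol (oxirane O α, cis to C5–OH) | O[C@@H]2C[C@@]4(CO4)C[C@H]3[C@@H](CC(C)=C3)[C@@H]2C(C)C | intermediate
27 | (3aR,4S,5R,7R,8aS)-2,7-dimethyl-4-(propan-2-yl)-3,3a,4,5,6,7,8,8a-octahydroazulene-5,7-diol | O[C@@H]2C[C@](C)(O)C[C@H]3[C@@H](CC(C)=C3)[C@@H]2C(C)C | intermediate
28 | 3-hydroxy-4-methoxybenzoic acid | COc1ccc(C(=O)O)cc1O | starting material
29 | tert-butyldimethylsilyl 3-[(tert-butyldimethylsilyl)oxy]-4-methoxybenzoate (not isolated) | COc1ccc(C(=O)O[Si](C)(C)C(C)(C)C)cc1O[Si](C)(C)C(C)(C)C | intermediate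
30 | 3-[(tert-butyldimethylsilyl)oxy]-4-methoxybenzoic acid | COc1ccc(C(=O)O)cc1O[Si](C)(C)C(C)(C)C | intermediate
31 | 3-[(tert-butyldimethylsilyl)oxy]-4-methoxybenzoic 2,4,6-trichlorobenzoic anhydride (not isolated) | COc1ccc(C(=O)OC(=O)c2c(Cl)cc(Cl)cc2Cl)cc1O[Si](C)(C)C(C)(C)C | intermediate
32 | (3aR,4S,5R,7R,8aS)-7-hydroxy-2,7-dimethyl-4-(propan-2-yl)-3,3a,4,5,6,7,8,8a-octahydroazulen-5-yl 3-[(tert-butyldimethylsilyl)oxy]-4-methoxybenzoate | COc1ccc(C(=O)O[C@@H]2C[C@](C)(O)C[C@H]3[C@@H](CC(C)=C3)[C@@H]2C(C)C)cc1O[Si](C)(C)C(C)(C)C | intermediate
33 | (1S,2R,3aR,4S,5R,7R,8aS)-1,2-epoxy-7-hydroxy-2,7-dimethyl-4-(propan-2-yl)decahydroazulen-5-yl 3-[(tert-butyldimethylsilyl)oxy]-4-methoxybenzoate | COc1ccc(C(=O)O[C@@H]2C[C@](C)(O)C[C@H]3[C@@H](C[C@@]4(C)O[C@@H]34)[C@@H]2C(C)C)cc1O[Si](C)(C)C(C)(C)C | intermediate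
34 | (1S,2R,3aR,4S,5R,7R,8aS)-1,2-epoxy-7-hydroxy-2,7-dimethyl-4-(propan-2-yl)decahydroazulen-5-yl 3-hydroxy-4-methoxybenzoate | COc1ccc(C(=O)O[C@@H]2C[C@](C)(O)C[C@H]3[C@@H](C[C@@]4(C)O[C@@H]34)[C@@H]2C(C)C)cc1O | target

## Step count and least certain steps

Total: 22 steps. Longest linear sequence: 21 steps (steps 1–18 and 20–22, from 1); step 19 is a one-step side branch.

Step 15 (key step). The most likely failure is capture of the C8 radical by a vinylnickel centre of another molecule (oligomerisation), or simple reduction of the C–I bond, because closure of a seven-membered ring at the metal is slower than closure of smaller rings. The fallback sets out from 23 and returns at 24. Zinc dust activated with LiCl in THF should insert into the C8–I bond only, giving the C8 alkylzinc iodide F1. Intramolecular Negishi coupling of F1 with the vinyl bromide (Pd(OAc)2, 2-dicyclohexylphosphino-2',6'-dimethoxybiphenyl, THF, slow addition, 50 °C) would then form the same C7–C8 bond by a polar two-electron pathway.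

Step 3. The most likely failure is erosion of the C4 configuration, through leakage into the chair transition state or incomplete control of enolate geometry. The fallback sets out from 7 as obtained (mixed with its C4 epimer) and returns at pure 7. Iodolactonisation (I2, NaHCO3, MeCN–H2O) turns the acids into rigid bicyclic lactones. The (3S,3aS,6R,6aR)-iodolactone F2 is separated by crystallisation or chromatography, and zinc in acetic acid regenerates 7 by reductive elimination.

Step 5. The most likely failure is loss of regiocontrol (oxygenation at C3a or at the C8a terminus of the allyl radical) and over-oxidation. The fallback sets out from 8 and returns at 9. An ene/[2,3]-sigmatropic hydroxylation with catalytic SeO2 and t-BuOOH should place oxygen on the ring CH2 and give the allylic alcohol F3 (either epimer), which MnO2 oxidises to 9.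

Step 13. The most likely failure is insufficient face selection, because the catalyst must tell a branched substituent from a methylene-linked one of similar bulk, together with drift of the β,γ-alkene into conjugation in 21. The fallback sets out from 20 and returns at 25, moving the control of C5 into the ring. The epimer mixture is silylated (t-BuMe2SiOTf, 2,6-lutidine) to the silyl ether mixture F4. This is cyclised under the conditions of step 15 to the epimeric hydroazulene silyl ethers F5 and desilylated (Bu4NF) to the epimeric alcohols F6. Dess–Martin oxidation gives the cycloheptanone F7. LiB(s-Bu)3H in THF at −78 °C should then attack from the face opposite the neighbouring isopropyl group and give the cis alcohol 25.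

Step 21. The most likely failure is poor facial selectivity, because the hindered tertiary hydroxyl binds vanadium slowly and undirected oxidation then competes. The fallback sets out from 27 and returns at 33. The epoxidation (VO(acac)2, t-BuOOH) is run on the diol, where the secondary C5 alkoxide anchors the metal and the cis-1,3-diol holds it on the α face, to give the epoxy diol F8. Yamaguchi acylation of F8 with 30 (through 31) then gives 33.

Step 1. The most likely failure is low enantioselection, since the two arms of this small enone differ little in size, together with loss of the volatile alcohol. The fallback sets out from 1 and returns at 4. Luche reduction (NaBH4, CeCl3·7H2O, MeOH) gives racemic cyclopent-2-en-1-ol F9, and methyl chloroformate with pyridine gives the racemic methyl carbonate F10. Palladium-catalysed deracemising allylic substitution with sodium 3-methylbutanoate should then give 4, using [Pd(C3H5)Cl]2, the enantiomer of the 1,2-diaminocyclohexane bis(2-diphenylphosphinobenzamide) ligand that leads to the (S)-ester, Hex4NBr and CH2Cl2–H2O.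

## Further compounds

F1 | step 15 | alkylzinc iodide from zinc insertion into the C8–I bond of 23 | CC(C)(C)[Si](C)(C)O[C@H](CC(Br)=C)[C@@H](C(C)C)[C@@H]1CC(C)=C[C@H]1C[Zn]I
F2 | step 3 | (3S,3aS,6R,6aR)-6-iodo-3-(propan-2-yl)hexahydro-2H-cyclopenta[b]furan-2-one | O=C1O[C@H]2[C@H](I)CC[C@H]2[C@@H]1C(C)C
F3 | step 5 | methyl (2S)-2-[(1R,4RS)-4-hydroxycyclopent-2-en-1-yl]-3-methylbutanoate | COC(=O)[C@@H](C(C)C)[C@H]1C=CC(O)C1
F4 | step 13 | tert-butyldimethylsilyl ether of 20 (C5 epimers) | CC(C)(C)[Si](C)(C)OC(CC(Br)=C)[C@@H](C(C)C)[C@@H]1CC(C)=C[C@H]1CI
F5 | step 13 | C5-epimeric mixture of 24 | CC(C)(C)[Si](C)(C)OC2CC(=C)C[C@H]3[C@@H](CC(C)=C3)[C@@H]2C(C)C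
F6 | step 13 | C5-epimeric mixture of 25 | OC2CC(=C)C[C@H]3[C@@H](CC(C)=C3)[C@@H]2C(C)C
F7 | step 13 | (3aR,4S,8aS)-2-methyl-7-methylidene-4-(propan-2-yl)-3a,4,6,7,8,8a-hexahydroazulen-5(3H)-one | O=C2CC(=C)C[C@H]3[C@@H](CC(C)=C3)[C@@H]2C(C)C
F8 | step 21 | (1S,2R,3aR,4S,5R,7R,8aS)-1,2-epoxy-2,7-dimethyl-4-(propan-2-yl)decahydroazulene-5,7-diol | O[C@@H]2C[C@](C)(O)C[C@H]3[C@@H](C[C@@]4(C)O[C@@H]34)[C@@H]2C(C)C
F9 | step 1 | rac-cyclopent-2-en-1-ol | OC1C=CCC1
F10 | step 1 | rac-cyclopent-2-en-1-yl methyl carbonate | COC(=O)OC1C=CCC1
A1 | alternative 1 | (3Z)-2,5-dimethyl-3-[(triisopropylsilyl)oxy]hexa-1,3-diene | CC(C)/C=C(\O[Si](C(C)C)(C(C)C)C(C)C)C(C)=C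
A2 | alternative 1 | (2E)-5-methylhexa-2,5-dienal | O=C/C=C/CC(C)=C
A3 | alternative 1 | (1S,5S,6S)-3-methyl-6-(2-methylprop-2-en-1-yl)-5-(propan-2-yl)-4-[(triisopropylsilyl)oxy]cyclohex-3-ene-1-carbaldehyde | CC(C)[Si](C(C)C)(C(C)C)OC1=C(C)C[C@H](C=O)[C@@H](CC(C)=C)[C@@H]1C(C)C
A4 | alternative 2 | (3aR,4S,5R,7R,8aS)-7-hydroxy-2,7-dimethyl-4-(propan-2-yl)-3,3a,4,5,6,7,8,8a-octahydroazulen-5-yl 2-oxo-2H-pyran-5-carboxylate | O=C(O[C@@H]2C[C@](C)(O)C[C@H]3[C@@H](CC(C)=C3)[C@@H]2C(C)C)c1ccc(=O)oc1
A5 | alternative 2 | tert-butyl[(2,2-dimethoxyethenyl)oxy]dimethylsilane | COC(OC)=CO[Si](C)(C)C(C)(C)C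
A6 | alternative 2 | (3aR,4S,5R,7R,8aS)-7-hydroxy-2,7-dimethyl-4-(propan-2-yl)-3,3a,4,5,6,7,8,8a-octahydroazulen-5-yl 3-[(tert-butyldimethylsilyl)oxy]-4-methoxybenzoate (same compound as 32) | COc1ccc(C(=O)O[C@@H]2C[C@](C)(O)C[C@H]3[C@@H](CC(C)=C3)[C@@H]2C(C)C)cc1O[Si](C)(C)C(C)(C)C
A7 | alternative 3 | eleven-membered (E)-allylic lactone (ring O–C2–C1=C8a–C8–C7–C6–C5–C4–C3a–C3) with isopropyl on C4 and the C5/C7 acetonide | O=C1C[C@H](C(C)C)[C@H]2C[C@](C)(OC(C)(C)O2)C/C=C/CO1
A8 | alternative 3 | trans-2-vinylcycloheptanecarboxylic acid with isopropyl on C4 and the C5/C7 acetonide, all centres as in the target | CC1(C)O[C@@H]2C[C@](C)(O1)C[C@H](C=C)[C@@H](C(=O)O)[C@@H]2C(C)C
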